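**Retrosynthetic overview** (atom numbers are those of the heavy atoms of the target SMILES read left to right; ring A = arene C18–C26, ring B = C13/C14/C15/C16/C18/C26, ring C = C3/C4/C11/C13/C14/C27, ring D = C4/N5/C9/O10/C11, ring E = N5–C9)
1. The plan rests on ring B being the keto tautomer (C16 ketone, C15 methylene, C13=C14): two oxidations earlier this is a C16 carbinol with saturated C13–C14, the pattern of a hydroxy-ortho-quinodimethane cycloadduct.
2. Key disconnection: C13–C14 and C15–C16, by intramolecular photoenolization/Diels–Alder of aldehyde 26 (ring A 2-alkylbenzaldehyde, vinyl ketone C14=C15 tethered through C11–C4=C3–C27), closing rings B and C at once.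
3. 26 comes from thiolactam 16 by Eschenmoser sulfide contraction with bromoacetone (C4=C3), C3 iodination and copper-catalysed methoxylation, and methylenation of the methyl ketone (C15).
4. Rings D and E come from an N-acyliminium closure of a hydroxy amide (C9); C11 comes from (S)-lactic acid by Seebach alkylation with 3,5-dimethoxybenzyl bromide; C16 is added by Vilsmeier formylation.
5. Ring order: A (purchased), D and E (step 6), B and C (step 13); then carbinol oxidation, C13–C14 dehydrogenation and chelation-controlled O19 demethylation.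

Key step: step 13

Assumption: the target is taken as the tautomer drawn (C16 ketone, C15 methylene, not the C16 naphthol); this keto form, held by the hydrogen bond from the C19 hydroxyl to the C16 carbonyl, is assumed to be the resting form, and steps 14 to 16 therefore avoid base.

**Step 1**
Reactants: 1 (S)-lactic acid; 2 pivalaldehyde
Product: 3 (2S,5S)-2-tert-butyl-5-methyl-1,3-dioxolan-4-one (cis)
Conditions: TsOH·H2O (cat.), H2SO4 (cat.), pentane, reflux, Dean–Stark; crystallization at −78 °C
Reagents that add atoms: none
Why: Acid-catalysed acetalization under equilibrating conditions should favour the cis dioxolanone, whose C2 centre is induced by the lactate centre (first stage of Seebach self-regeneration of stereocentres).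

**Step 2**
Reactants: 3 (2S,5S)-2-tert-butyl-5-methyl-1,3-dioxolan-4-one; 4 3,5-dimethoxybenzyl bromide
Product: 6 (2S,5R)-2-tert-butyl-5-(3,5-dimethoxybenzyl)-5-methyl-1,3-dioxolan-4-one, via lithium enolate 5 (not isolated)
Conditions: LiN(iPr)2, THF, −78 °C; then 4, −78 → −20 °C
Reagents that add atoms: none
Why: Enolate alkylation with a reactive benzylic bromide should occur on the face opposite the tert-butyl group, so the benzyl group takes the place of the former hydrogen and the quaternary centre (later C11, R) is set with overall retention.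

**Step 3**
Reactants: 6 (2S,5R)-2-tert-butyl-5-(3,5-dimethoxybenzyl)-5-methyl-1,3-dioxolan-4-one
Product: 8 (2S,5R)-2-tert-butyl-5-(2-formyl-3,5-dimethoxybenzyl)-5-methyl-1,3-dioxolan-4-one, via iminium chloride 7 (not isolated)
Conditions: POCl3, DMF, 0 → 60 °C; then aq. NaOAc
Reagents that add atoms: N,N-dimethylformamide, CN(C)C=O; water, O
Why: Vilsmeier–Haack formylation of the 3,5-dimethoxybenzyl ring should go to the position next to the benzylic carbon (ortho to one methoxy, para to the other; both such positions are equivalent), the site between the two methoxy groups being more hindered.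

**Step 4**
Reactants: 8 (2S,5R)-2-tert-butyl-5-(2-formyl-3,5-dimethoxybenzyl)-5-methyl-1,3-dioxolan-4-one
Product: 10 (R)-3-(2-formyl-3,5-dimethoxyphenyl)-2-hydroxy-2-methylpropanoic acid, via lithium carboxylate 9 (not isolated)
Conditions: LiOH, THF/MeOH/H2O, 40 °C; then 1 M HCl to pH 3
Reagents that add atoms: lithium hydroxide, [Li+].[OH-]
Why: Saponification of the acylal releases pivalaldehyde and the α-hydroxy acid; the quaternary centre cannot epimerize and the aldehyde has no α-hydrogen.

**Step 5**
Reactants: 10 (R)-3-(2-formyl-3,5-dimethoxyphenyl)-2-hydroxy-2-methylpropanoic acid; 11 4,4-diethoxybutan-1-amine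
Product: 13 (R)-N-(4,4-diethoxybutyl)-3-(2-formyl-3,5-dimethoxyphenyl)-2-hydroxy-2-methylpropanamide, via azabenzotriazolyl ester 12 (not isolated)
Conditions: DIC, HOAt, CH2Cl2/DMF, 0 °C (pre-activation); then 11, rt
Reagents that add atoms: none
Why: Carbodiimide/HOAt amide coupling tolerates the free tertiary hydroxyl, and the hindered, doubly donor-substituted aldehyde should form imine only slowly and reversibly (any imine is cleaved on aqueous work-up and in step 6).

**Step 6**
Reactants: 13 (R)-N-(4,4-diethoxybutyl)-3-(2-formyl-3,5-dimethoxyphenyl)-2-hydroxy-2-methylpropanamide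
Product: 15 (2R,7aS)-2-[2-(1,3-dioxolan-2-yl)-3,5-dimethoxybenzyl]-2-methyltetrahydropyrrolo[2,1-b][1,3]oxazol-3(2H)-one, via lactam aldehyde 14 (not isolated)
Conditions: TsOH·H2O (10 mol%), ethylene glycol, PhH, reflux, Dean–Stark
Reagents that add atoms: ethylene glycol, OCCO
Why: Acid ionizes the diethyl acetal, the amide nitrogen closes ring E to an N-acyliminium ion and the tertiary hydroxyl traps it to close ring D (N-acyliminium cyclization), while the same acid and glycol mask the aldehyde as its dioxolane; C9 forms reversibly, so both epimers are expected, the (7aS) epimer (C8 anti to the C11 methyl) is separated and the other is returned to the same conditions.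

**Step 7**
Reactants: 15 (2R,7aS)-2-[2-(1,3-dioxolan-2-yl)-3,5-dimethoxybenzyl]-2-methyltetrahydropyrrolo[2,1-b][1,3]oxazol-3(2H)-one
Product: 16 (2R,7aS)-2-[2-(1,3-dioxolan-2-yl)-3,5-dimethoxybenzyl]-2-methyltetrahydropyrrolo[2,1-b][1,3]oxazole-3(2H)-thione
Conditions: Lawesson's reagent (0.6 equiv), PhMe, 80 °C
Reagents that add atoms: Lawesson's reagent, COc1ccc(cc1)P1(=S)SP(=S)(S1)c1ccc(OC)cc1
Why: Thionation of a tertiary lactam by Lawesson's reagent is faster than reaction at ethers, acetals or the aminal, and the conditions are neutral, so C9 should not scramble.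

**Step 8**
Reactants: 16 thiolactam; 17 bromoacetone
Product: 19 (E)-1-[(2R,7aS)-2-[2-(1,3-dioxolan-2-yl)-3,5-dimethoxybenzyl]-2-methyltetrahydropyrrolo[2,1-b][1,3]oxazol-3(2H)-ylidene]propan-2-one, via thioiminium bromide 18 (not isolated)
Conditions: 17, MeCN, rt; then PPh3, Et3N, 60 °C
Reagents that add atoms: none
Why: Eschenmoser sulfide contraction (S-alkylation, intramolecular C–C bond formation to the episulfide, sulfur abstraction by phosphine) forms C4=C3 even next to the quaternary C11, and the acetyl group should sit syn to C11 because the alternative eclipses the N5–C6 methylene.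

**Step 9**
Reactants: 19 C3-unsubstituted enaminone
Product: 20 (Z)-1-iodo-1-[(2R,7aS)-2-[2-(1,3-dioxolan-2-yl)-3,5-dimethoxybenzyl]-2-methyltetrahydropyrrolo[2,1-b][1,3]oxazol-3(2H)-ylidene]propan-2-one
Conditions: NIS (1.05 equiv), CH2Cl2, −20 → 0 °C, dark
Reagents that add atoms: N-iodosuccinimide, O=C1CCC(=O)N1I
Why: The α-carbon C3 of the vinylogous amide is by far the most nucleophilic site, so electrophilic iodination should occur there before the methoxyarene reacts.

**Step 10**
Reactants: 20 C3 iodide
Product: 21 (Z)-1-methoxy-1-[(2R,7aS)-2-[2-(1,3-dioxolan-2-yl)-3,5-dimethoxybenzyl]-2-methyltetrahydropyrrolo[2,1-b][1,3]oxazol-3(2H)-ylidene]propan-2-one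
Conditions: CuI (20 mol%), 3,4,7,8-tetramethyl-1,10-phenanthroline (40 mol%), Cs2CO3, MeOH/PhMe, 90 °C
Reagents that add atoms: methanol, CO
Why: Copper-catalysed Ullmann-type C–O coupling of a vinyl iodide with an alcohol installs the C3 methyl ether; the push–pull C4=C3 bond rotates easily and should rest with the acetyl group syn to C11.

**Step 11**
Reactants: 21 C3-methoxy methyl ketone
Product: 25 (Z)-1-methoxy-1-[(2R,7aS)-2-[2-(1,3-dioxolan-2-yl)-3,5-dimethoxybenzyl]-2-methyltetrahydropyrrolo[2,1-b][1,3]oxazol-3(2H)-ylidene]but-3-en-2-one, via lithium enolate 22 (not isolated), via Mannich base 23 (not isolated), via ammonium iodide 24 (not isolated)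
Conditions: LiN(SiMe3)2, THF, −78 °C; CH2=NMe2+ I−, −78 → 0 °C; then MeI, rt; then aq. NaHCO3, CH2Cl2
Reagents that add atoms: Eschenmoser's salt, C=[N+](C)C.[I-]
Why: The methyl group is the only enolizable position, so its enolate is aminomethylated (Mannich reaction) and the quaternized amine is lost by β-elimination to give the vinyl ketone C14=C15.

**Step 12**
Reactants: 25 vinyl ketone dioxolane
Product: 26 2-{[(2R,3Z,7aS)-3-(1-methoxy-2-oxobut-3-en-1-ylidene)-2-methylhexahydropyrrolo[2,1-b][1,3]oxazol-2-yl]methyl}-4,6-dimethoxybenzaldehyde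
Conditions: PPTS (cat.), acetone/H2O, rt
Reagents that add atoms: water, O
Why: The dioxolane of a 2,4-dimethoxybenzaldehyde hydrolyses under very mild acid, which should spare the vinyl ketone and the aminal C9, whose nitrogen lone pair is tied up in the vinylogous amide.

**Step 13**
Reactants: 26 ring A aldehyde tethered to the enaminone vinyl ketone
Product: 28 pentacyclic C16 carbinol (9S,11R; H at C13 and C14 and C16 all on one face of ring B; cis B/C fusion), via photodienol 27 (not isolated)
Conditions: hν (365 nm), Ti(OiPr)4 (2 equiv), degassed PhMe (5 mM), 25 °C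
Reagents that add atoms: none
Why: Excitation of the aryl aldehyde is followed by 1,5-hydrogen transfer from the C13 methylene to the carbonyl oxygen, giving the (E)-dienol 27 across C16=C18–C26=C13, which Ti(OiPr)4 holds as a titanium dienolate while also binding the C27 carbonyl, so the vinylogous-amide donation is offset and C14=C15 regains acceptor character. The dienol then adds suprafacially to C14=C15 in an intramolecular [4+2] cycloaddition; the closest known reaction type is the intramolecular photoenolization/Diels–Alder reaction of ortho-alkylbenzaldehydes with a tethered enone, together with its Ti(OiPr)4-mediated intermolecular form. Ring B closes as the six-membered carbocycle of the cycloaddition itself (bonds C13–C14 and C15–C16), and ring C closes as the six-membered ring spanned by the four-atom tether C11–C4=C3–C27 between C13 and C14 (fused, type 1 intramolecular mode). C16 follows from the (E)-dienol with the hydroxyl outside; C14 follows from the endo placement of C27 under the diene, which the short planar tether and the titanium bridge between O16 and O27 both demand; C13 follows from the C11 centre, because allylic strain with the ring A C25–H should favour the C13–C11 rotamer in which C4 and O10 straddle that hydrogen and the methyl points away. The step needs the fused regiochemistry, which the tether enforces (the bridged mode would require a seven-membered ring), and it needs ring closure to outrun reketonization of the dienol and light absorption by the enaminone, for which the tethered dienophile, the titanium-bound dienol and dilute degassed solution are relied on. The three new centres are removed in steps 14 and 15, so their control, and in particular the face selection at C13, is not critical.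

**Step 14**
Reactants: 28 pentacyclic C16 carbinol
Product: 29 C16,C27 diketone (9S,11R; C13–H and C14–H cis)
Conditions: Dess–Martin periodinane, CH2Cl2, 0 °C → rt
Reagents that add atoms: none
Why: Dess–Martin oxidation of the secondary benzylic alcohol gives the aryl ketone under near-neutral conditions that the enaminone and the aminal should tolerate, and it removes the C16 stereocentre.

**Step 15**
Reactants: 29 C16,C27 diketone
Product: 30 O19-methyl ether of the target (C13=C14, C15 methylene, C16 ketone)
Conditions: DDQ (1.2 equiv), 1,4-dioxane, 80 °C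
Reagents that add atoms: none
Why: DDQ dehydrogenates the 1,4-diketone through its enol by hydride abstraction, and whichever enone isomer forms first, the isomers share the C16 dienol and should settle as the C13=C14 isomer conjugated with ring A and C27, which removes the C13 and C14 centres.

**Step 16**
Reactants: 30 O19-methyl ether of the target
Product: 32 target CNP0528850.1, via boron aryloxide 31 (not isolated)
Conditions: BCl3 (2.5 equiv), CH2Cl2, −78 → −40 °C; then MeOH, pH 7 buffer
Reagents that add atoms: none
Why: BCl3 binds the C16 carbonyl and the peri O19 methyl ether in a six-membered chelate, so chloride should remove only that methyl group at low temperature (O22 and O3 lack such a chelate), and since the aminal C9 can reopen and reclose under the Lewis acid it should settle with C8 anti to the pseudo-axial C11 methyl, the configuration drawn.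

**Compound list**
1 | (S)-lactic acid | C[C@H](O)C(=O)O | starting material
2 | pivalaldehyde | CC(C)(C)C=O | starting material
3 | (2S,5S)-2-tert-butyl-5-methyl-1,3-dioxolan-4-one | C[C@@H]1O[C@H](C(C)(C)C)OC1=O | intermediate
4 | 3,5-dimethoxybenzyl bromide | COc1cc(CBr)cc(OC)c1 | starting material
5 | lithium enolate of 3 | CC1=C([O-])O[C@@H](C(C)(C)C)O1.[Li+] | intermediate
6 | (2S,5R)-2-tert-butyl-5-(3,5-dimethoxybenzyl)-5-methyl-1,3-dioxolan-4-one | C[C@]1(Cc2cc(OC)cc(OC)c2)O[C@H](C(C)(C)C)OC1=O | intermediate
7 | aryl N,N-dimethyliminium chloride of 6 (at the ring position next to the benzylic carbon) | C[C@]1(Cc2cc(OC)cc(OC)c2C=[N+](C)C)O[C@H](C(C)(C)C)OC1=O.[Cl-] | intermediate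
8 | (2S,5R)-2-tert-butyl-5-(2-formyl-3,5-dimethoxybenzyl)-5-methyl-1,3-dioxolan-4-one | C[C@]1(Cc2cc(OC)cc(OC)c2C=O)O[C@H](C(C)(C)C)OC1=O | intermediate
9 | lithium (R)-3-(2-formyl-3,5-dimethoxyphenyl)-2-hydroxy-2-methylpropanoate | C[C@@](O)(Cc1cc(OC)cc(OC)c1C=O)C(=O)[O-].[Li+] | intermediate
10 | (R)-3-(2-formyl-3,5-dimethoxyphenyl)-2-hydroxy-2-methylpropanoic acid | C[C@@](O)(Cc1cc(OC)cc(OC)c1C=O)C(=O)O | intermediate
11 | 4,4-diethoxybutan-1-amine (4-aminobutanal diethyl acetal) | CCOC(CCCN)OCC | starting material
12 | 7-azabenzotriazol-1-yl ester of 10 | C[C@@](O)(Cc1cc(OC)cc(OC)c1C=O)C(=O)On1nnc2cccnc12 | intermediate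
13 | (R)-N-(4,4-diethoxybutyl)-3-(2-formyl-3,5-dimethoxyphenyl)-2-hydroxy-2-methylpropanamide | C[C@@](O)(Cc1cc(OC)cc(OC)c1C=O)C(=O)NCCCC(OCC)OCC | intermediate
14 | 2-{[(2R,7aS)-2-methyl-3-oxohexahydropyrrolo[2,1-b][1,3]oxazol-2-yl]methyl}-4,6-dimethoxybenzaldehyde | O=Cc1c(OC)cc(OC)cc1C[C@@]1(C)O[C@H]2CCCN2C1=O | intermediate
15 | (2R,7aS)-2-[2-(1,3-dioxolan-2-yl)-3,5-dimethoxybenzyl]-2-methyltetrahydropyrrolo[2,1-b][1,3]oxazol-3(2H)-one | COc1cc(OC)c(C2OCCO2)c(C[C@@]2(C)O[C@H]3CCCN3C2=O)c1 | intermediate
16 | (2R,7aS)-2-[2-(1,3-dioxolan-2-yl)-3,5-dimethoxybenzyl]-2-methyltetrahydropyrrolo[2,1-b][1,3]oxazole-3(2H)-thione | COc1cc(OC)c(C2OCCO2)c(C[C@@]2(C)O[C@H]3CCCN3C2=S)c1 | intermediate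
17 | bromoacetone | CC(=O)CBr | starting material
18 | S-(2-oxopropyl) thioiminium bromide of 16 | COc1cc(OC)c(C2OCCO2)c(C[C@@]2(C)O[C@H]3CCC[N+]3=C2SCC(C)=O)c1.[Br-] | intermediate
19 | (E)-enaminone methyl ketone, C3–H (acetyl syn to C11) | COc1cc(OC)c(C2OCCO2)c(C[C@@]2(C)O[C@H]3CCCN3/C2=C/C(C)=O)c1 | intermediate
20 | (Z)-C3-iodo enaminone methyl ketone | COc1cc(OC)c(C2OCCO2)c(C[C@@]2(C)O[C@H]3CCCN3/C2=C(\I)C(C)=O)c1 | intermediate
21 | (Z)-C3-methoxy enaminone methyl ketone | COc1cc(OC)c(C2OCCO2)c(C[C@@]2(C)O[C@H]3CCCN3/C2=C(\OC)C(C)=O)c1 | intermediate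
22 | lithium enolate of 21 at the methyl ketone | COc1cc(OC)c(C2OCCO2)c(C[C@@]2(C)O[C@H]3CCCN3/C2=C(\OC)C(=C)[O-])c1.[Li+] | intermediate
23 | Mannich base, 2-(dimethylamino)ethyl ketone | COc1cc(OC)c(C2OCCO2)c(C[C@@]2(C)O[C@H]3CCCN3/C2=C(\OC)C(=O)CCN(C)C)c1 | intermediate
24 | trimethylammonium iodide of 23 | COc1cc(OC)c(C2OCCO2)c(C[C@@]2(C)O[C@H]3CCCN3/C2=C(\OC)C(=O)CC[N+](C)(C)C)c1.[I-] | intermediate
25 | (Z)-C3-methoxy enaminone vinyl ketone, aldehyde as dioxolane | COc1cc(OC)c(C2OCCO2)c(C[C@@]2(C)O[C@H]3CCCN3/C2=C(\OC)C(=O)C=C)c1 | intermediate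
26 | 2-{[(2R,3Z,7aS)-3-(1-methoxy-2-oxobut-3-en-1-ylidene)-2-methylhexahydropyrrolo[2,1-b][1,3]oxazol-2-yl]methyl}-4,6-dimethoxybenzaldehyde | O=Cc1c(OC)cc(OC)cc1C[C@@]1(C)O[C@H]2CCCN2/C1=C(\OC)C(=O)C=C | intermediate
27 | (E)-dienol (hydroxy-ortho-quinodimethane) of 26, hydroxyl and C11 both outside, drawn without titanium | O/C=C1\C(OC)=CC(OC)=C/C1=C\[C@@]1(C)O[C@H]2CCCN2/C1=C(\OC)C(=O)C=C | intermediate
28 | pentacyclic C16 carbinol, cis-fused at C13/C14, hydrogens at C13, C14 and C16 on one face of ring B, ring B on the O10 face of ring C | O[C@@H]1C[C@@H]2C(=O)C(OC)=C3N4CCC[C@@H]4O[C@]3(C)[C@@H]2c2cc(OC)cc(OC)c21 | intermediate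
29 | pentacyclic C16,C27 diketone with saturated C13–C14 | O=C1C[C@@H]2C(=O)C(OC)=C3N4CCC[C@@H]4O[C@]3(C)[C@@H]2c2cc(OC)cc(OC)c21 | intermediate
30 | O19-methyl ether of the target | COC1=C2N3CCC[C@@H]3O[C@]2(C)C2=C(CC(=O)c3c(OC)cc(OC)cc32)C1=O | intermediate
31 | O19 dichloroboron aryloxide of the target | COC1=C2N3CCC[C@@H]3O[C@]2(C)C2=C(CC(=O)c3c(OB(Cl)Cl)cc(OC)cc32)C1=O | intermediate
32 | CNP0528850.1 (9S,11R) | COC1=C2N3CCC[C@@H]3O[C@]2(C)C2=C(CC(=O)c3c(O)cc(OC)cc32)C1=O | target

**Step count:** 16 steps in total; the longest linear sequence is 16 steps (from 1).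

**Steps most likely to fail**

Step 13 (key step). Reketonization of the photodienol may outrun the slow closure onto the donor-weakened dienophile, and the amino-dienone chromophore may take up part of the light. The fallback separates the photochemical event from the cycloaddition and sets out from 26. Irradiation of 26 at 350–365 nm in benzene saturated with SO2 should intercept the (E)-dienol by cheletropic addition and give the cyclic hydroxy sulfone F1 (one cis isomer drawn). After removal of excess SO2, F1 is heated in toluene at 80–100 °C in the dark, where cheletropic loss of SO2 regenerates the same dienol slowly and at a temperature at which the intramolecular Diels–Alder closure should be fast. The route is rejoined at 28.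

Step 10. Protodeiodination and slow C–O bond formation at the congested, fully substituted vinyl iodide may stall the copper coupling. The fallback brings in the oxygen as an electrophile and sets out from 19. Dibenzoyl peroxide in CH2Cl2 at 0 °C should attack the nucleophilic C3 and give the C3-benzoyloxy enaminone F2. K2CO3 in MeOH then removes the benzoate to give the C3-hydroxy enaminone F3, and MeI with K2CO3 in acetone methylates the enolic oxygen. The route is rejoined at 21.

Step 15. Electron-transfer oxidation of the enaminone or of the aminal C9–H by DDQ may compete with hydride abstraction next to the ketones. The fallback is a Saegusa–Ito dehydrogenation and sets out from 29. Kinetic deprotonation at C15 with LiN(SiMe3)2 and trapping with Me3SiCl at −78 °C should give the C16 trimethylsilyl enol ether F4. Pd(OAc)2 in MeCN at rt then gives the C14=C15 ene-dione isomer F5, which on silica gel or with a trace of TsOH should shift its C13 hydrogen to C15 through the common dienol. The route is rejoined at 30.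

**Further compounds**
F1 | step 13 | cyclic hydroxy sulfone from 26 (1-hydroxy-1,3-dihydrobenzo[c]thiophene 2,2-dioxide, C16–OH and C13–C11 cis) | O[C@H]1c2c(OC)cc(OC)cc2[C@@H]([C@@]2(C)O[C@H]3CCCN3/C2=C(\OC)C(=O)C=C)S1(=O)=O
F2 | step 10 | C3-benzoyloxy enaminone methyl ketone | COc1cc(OC)c(C2OCCO2)c(C[C@@]2(C)O[C@H]3CCCN3/C2=C(\OC(=O)c3ccccc3)C(C)=O)c1
F3 | step 10 | C3-hydroxy enaminone methyl ketone | COc1cc(OC)c(C2OCCO2)c(C[C@@]2(C)O[C@H]3CCCN3/C2=C(\O)C(C)=O)c1
F4 | step 15 | C16 trimethylsilyl enol ether of 29 (C15=C16) | C[Si](C)(C)OC1=C[C@@H]2C(=O)C(OC)=C3N4CCC[C@@H]4O[C@]3(C)[C@@H]2c2cc(OC)cc(OC)c21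
F5 | step 15 | C14=C15 ene-dione isomer of 30 | O=C1C=C2C(=O)C(OC)=C3N4CCC[C@@H]4O[C@]3(C)[C@@H]2c2cc(OC)cc(OC)c21
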